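**Assumption (one line):** the SMILES is read as the ent-labdane (3R,4S,5S,9R,10S) with the C3 ester oxygen and the C18 CH2OH both equatorial, a 13E alkene and a (Z)-2-methylbut-2-enoate (angelate); angelic anhydride is taken as a purchasable reagent.

## Retrosynthetic overview

1. Target 8 ⇐ bis-TBS 3-angelate 7 by removal of the two silyl groups.
2. 7 ⇐ bis-silylated (2R,3R)-epoxy alcohol 5 + angelic anhydride 6 by one Ti(III) radical cascade: ring A forms first (C4–C5), then ring B (C9–C10), the 8(17)-alkene forms on termination, and the C3 oxygen is acylated in the same flask.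
3. 5 ⇐ (E)-allylic alcohol 3 by Sharpless asymmetric epoxidation. This is the key step: the C–O bond it makes becomes the C3–O ester bond and is the only external source of chirality.
4. 3 ⇐ geranylgeranyl TBS ether 2 by allylic C–H hydroxylation (the C18–O bond) ⇐ geranylgeraniol 1.

## Route

Step 1
Reactants: 1 geranylgeraniol
Product: 2 geranylgeranyl TBS ether
Conditions: TBSCl (1.1 equiv), imidazole (2 equiv), CH2Cl2, 0 °C to rt
Reagents that add atoms: tert-butyldimethylsilyl chloride, CC(C)(C)[Si](C)(C)Cl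
Why: Imidazole-promoted O-silylation of the only hydroxyl masks the future C15–OH with a group that survives Se(IV)/peroxide, Ti(IV)/peroxide and Ti(III) and leaves with fluoride at the end; no stereocentre is formed.

Step 2
Reactants: 2 geranylgeranyl TBS ether
Product: 3 (14E)-16-hydroxygeranylgeranyl TBS ether
Conditions: SeO2 (0.2 equiv), t-BuOOH (3 equiv), salicylic acid (0.1 equiv), CH2Cl2, 0 °C to rt, stopped near 60% conversion, 2 recycled
Reagents that add atoms: tert-butyl hydroperoxide, CC(C)(C)OO; selenium dioxide, O=[Se]=O (catalytic oxygen relay)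
Why: Riley allylic oxidation (Se(IV) ene reaction then [2,3]-sigmatropic shift) hydroxylates the (E)-methyl group of the terminal, least hindered trisubstituted alkene and returns that alkene in place with E geometry, so the new oxygen becomes the equatorial C18–OH; no stereocentre is formed.

Step 3
Reactants: 3 (14E)-16-hydroxygeranylgeranyl TBS ether
Product: 5 bis-TBS (2R,3R)-epoxide, via epoxy alcohol 4 (not isolated)
Conditions: Ti(OiPr)4 (10 mol%), D-(−)-diethyl tartrate (12 mol%), t-BuOOH (1.2 equiv, in decane), 4 Å MS, CH2Cl2, −25 °C; then imidazole (3 equiv), TBSCl (1.5 equiv), −25 to 0 °C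
Reagents that add atoms: tert-butyl hydroperoxide, CC(C)(C)OO; tert-butyldimethylsilyl chloride, CC(C)(C)[Si](C)(C)Cl
Why: Sharpless asymmetric epoxidation epoxidises only the allylic-alcohol alkene, and the D-(−)-tartrate titanium complex delivers oxygen to the face that gives the (2R,3R)-epoxy alcohol (the CH carbon becomes C3 R of the target), while in situ silylation caps the primary hydroxyl so that O18 stays distinguishable from the future O3.

Step 4
Reactants: 5 bis-TBS (2R,3R)-epoxide; 6 angelic anhydride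
Product: 7 bis-TBS ent-labdadiene 3-angelate
Conditions: Cp2TiCl2 (20 mol%), Mn dust (2 equiv), 2,4,6-collidine (1 equiv), degassed THF (0.02 M), rt; 6 (2 equiv) added by syringe pump over 6 h, then 40 °C; aq. NH4Cl work-up
Reagents that add atoms: none
Why: Proposed new method: Cp2Ti(III)Cl opens the epoxide at its tertiary carbon, the resulting β-titanoxy radical closes ring A and then ring B through a chair–chair 6-endo/6-endo cascade with the titanoxy group and the bulkier CH2OTBS group equatorial (setting C4 S, C5 S, C10 S and C9 R relative to C3 R), the tertiary C8 radical is trapped by Ti(III) and loses a C17 hydrogen to give the exocyclic alkene, and, instead of the usual Me3SiCl/collidine, the Ti(IV)–O bond is cleaved by O-acyl transfer from slowly added angelic anhydride, which gives the hindered C3 angelate without a free alkoxide or nucleophilic amine that could isomerise Z to E and leaves a Ti(IV) carboxylate that Mn reduces back to Ti(III); the closest known reaction type is the titanocene(III)-catalysed radical cyclisation of epoxypolyenes with silyl chloride or collidinium turnover, combined with the acylation of titanium alkoxides by anhydrides.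

Step 5
Reactants: 7 bis-TBS ent-labdadiene 3-angelate
Product: 8 target, ent-3β-angeloyloxylabda-8(17),13E-diene-15,18-diol
Conditions: HF·pyridine, pyridine, THF, 0 °C to rt
Reagents that add atoms: none
Why: Fluoride-driven Si–O cleavage under buffered acidic conditions removes both primary TBS groups without forming an alkoxide, so no 3→18 acyl shift or Z→E isomerisation of the angelate is expected and no stereocentre is touched.

## Compound list

1 | geranylgeraniol, (2E,6E,10E)-3,7,11,15-tetramethylhexadeca-2,6,10,14-tetraen-1-ol | CC(C)=CCC/C(C)=C/CC/C(C)=C/CC/C(C)=C/CO | starting material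

2 | tert-butyldimethyl{[(2E,6E,10E)-3,7,11,15-tetramethylhexadeca-2,6,10,14-tetraen-1-yl]oxy}silane | CC(C)=CCC/C(C)=C/CC/C(C)=C/CC/C(C)=C/CO[Si](C)(C)C(C)(C)C | intermediate

3 | (2E,6E,10E,14E)-16-[(tert-butyldimethylsilyl)oxy]-2,6,10,14-tetramethylhexadeca-2,6,10,14-tetraen-1-ol | OC/C(C)=C/CC/C(C)=C/CC/C(C)=C/CC/C(C)=C/CO[Si](C)(C)C(C)(C)C | intermediate

4 | [(2R,3R)-3-{(3E,7E,11E)-13-[(tert-butyldimethylsilyl)oxy]-3,7,11-trimethyltrideca-3,7,11-trien-1-yl}-2-methyloxiran-2-yl]methanol | OC[C@@]1(C)O[C@@H]1CC/C(C)=C/CC/C(C)=C/CC/C(C)=C/CO[Si](C)(C)C(C)(C)C | intermediate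

5 | TBS ether of 4, (2R,3R)-2-{[(tert-butyldimethylsilyl)oxy]methyl}-3-{(3E,7E,11E)-13-[(tert-butyldimethylsilyl)oxy]-3,7,11-trimethyltrideca-3,7,11-trien-1-yl}-2-methyloxirane | CC(C)(C)[Si](C)(C)OC[C@@]1(C)O[C@@H]1CC/C(C)=C/CC/C(C)=C/CC/C(C)=C/CO[Si](C)(C)C(C)(C)C | intermediate

6 | angelic anhydride, (2Z)-2-methylbut-2-enoic anhydride | C/C=C(/C)C(=O)OC(=O)/C(C)=C\C | starting material

7 | (3R,4S,5S,9R,10S)-15,18-bis[(tert-butyldimethylsilyl)oxy]-ent-labda-8(17),13E-dien-3-yl (2Z)-2-methylbut-2-enoate (trans-decalin; C3 ester O and C18 CH2OTBS equatorial; C19 and C20 methyls axial and cis; C9 side chain cis to C20) | C=C1CC[C@H]2[C@@](C)(CC[C@@H](OC(=O)/C(C)=C\C)[C@]2(C)CO[Si](C)(C)C(C)(C)C)[C@@H]1CC/C(C)=C/CO[Si](C)(C)C(C)(C)C | intermediate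

8 | (3R,4S,5S,9R,10S)-15,18-dihydroxy-ent-labda-8(17),13E-dien-3-yl (2Z)-2-methylbut-2-enoate (CNP0118197.1) | C=C1CC[C@H]2[C@@](C)(CC[C@@H](OC(=O)/C(C)=C\C)[C@]2(C)CO)[C@@H]1CC/C(C)=C/CO | target

## Step count and risks

Total step count: 5. Longest linear sequence: 5 (from 1).

The three steps most likely to fail:

**Step 2.** The Riley oxidation gives modest conversion, competes with oxidation at internal allylic CH2 groups and can over-oxidise to the enal. The fallback sets out from 2 and comes back at 3, and builds the (E)-allylic alcohol by degradation and olefination instead of C–H oxidation. NBS in THF/H2O at 0 °C gives the racemic terminal bromohydrin F1. K2CO3 in MeOH closes it to the racemic 14,15-epoxide F2. HIO4 in THF/H2O cleaves this to the trisnor aldehyde F3. Wittig reaction with Ph3P=C(CH3)CO2Et gives the (E)-ethyl ester F4, and DIBAL-H in CH2Cl2 at −78 °C returns 3.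

**Step 4 (the new step).** Acyl transfer to the hindered titanium alkoxide may be too slow to turn the catalyst over, radicals may add to the anhydride, and the equatorial preference of CH2OTBS at C4 may be only moderate because the C4 radical is planar. The fallback uses known chemistry, sets out from 5 and comes back at 7. Stoichiometric Cp2TiCl (from Cp2TiCl2 and Mn in THF at rt, aqueous acid work-up) effects the same radical bicyclisation and gives the free bis-TBS 3-ol F5, from which any C4 epimer is removed by chromatography. F5 is then deprotonated with LiHMDS in THF at −20 °C and acylated with 6 to give 7.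

**Step 5.** The neopentyl-type C18 silyl ether may need forcing conditions, which risk a 3→18 acyl shift or isomerisation of the exocyclic alkene. The fallback sets out from 4 (isolated after a tartaric acid work-up of step 3) and comes back at 8, and uses an oxidatively removable group on O18. NaH, PMBCl and Bu4NI in THF give the PMB ether F6. The conditions of step 4 convert it into the PMB-protected angelate F7. DDQ in CH2Cl2/pH 7 buffer frees O18 to give the C18 alcohol F8, and CSA in MeOH at 0 °C removes the allylic TBS group to give 8.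

## Further compounds

F1 | step 2 | racemic (6E,10E,14E)-3-bromo-16-[(tert-butyldimethylsilyl)oxy]-2,6,10,14-tetramethylhexadeca-6,10,14-trien-2-ol | CC(C)(O)C(Br)CC/C(C)=C/CC/C(C)=C/CC/C(C)=C/CO[Si](C)(C)C(C)(C)C
F2 | step 2 | racemic tert-butyl{[(2E,6E,10E)-13-(3,3-dimethyloxiran-2-yl)-3,7,11-trimethyltrideca-2,6,10-trien-1-yl]oxy}dimethylsilane | CC1(C)OC1CC/C(C)=C/CC/C(C)=C/CC/C(C)=C/CO[Si](C)(C)C(C)(C)C
F3 | step 2 | (4E,8E,12E)-14-[(tert-butyldimethylsilyl)oxy]-4,8,12-trimethyltetradeca-4,8,12-trienal | O=CCC/C(C)=C/CC/C(C)=C/CC/C(C)=C/CO[Si](C)(C)C(C)(C)C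
F4 | step 2 | ethyl (2E,6E,10E,14E)-16-[(tert-butyldimethylsilyl)oxy]-2,6,10,14-tetramethylhexadeca-2,6,10,14-tetraenoate | CCOC(=O)/C(C)=C/CC/C(C)=C/CC/C(C)=C/CC/C(C)=C/CO[Si](C)(C)C(C)(C)C
F5 | step 4 | (3R,4S,5S,9R,10S)-15,18-bis[(tert-butyldimethylsilyl)oxy]-ent-labda-8(17),13E-dien-3-ol | C=C1CC[C@H]2[C@@](C)(CC[C@@H](O)[C@]2(C)CO[Si](C)(C)C(C)(C)C)[C@@H]1CC/C(C)=C/CO[Si](C)(C)C(C)(C)C
F6 | step 5 | (2R,3R)-3-{(3E,7E,11E)-13-[(tert-butyldimethylsilyl)oxy]-3,7,11-trimethyltrideca-3,7,11-trien-1-yl}-2-{[(4-methoxybenzyl)oxy]methyl}-2-methyloxirane | COc1ccc(COC[C@@]2(C)O[C@@H]2CC/C(C)=C/CC/C(C)=C/CC/C(C)=C/CO[Si](C)(C)C(C)(C)C)cc1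
F7 | step 5 | (3R,4S,5S,9R,10S)-15-[(tert-butyldimethylsilyl)oxy]-18-[(4-methoxybenzyl)oxy]-ent-labda-8(17),13E-dien-3-yl (2Z)-2-methylbut-2-enoate | C=C1CC[C@H]2[C@@](C)(CC[C@@H](OC(=O)/C(C)=C\C)[C@]2(C)COCc3ccc(OC)cc3)[C@@H]1CC/C(C)=C/CO[Si](C)(C)C(C)(C)C
F8 | step 5 | (3R,4S,5S,9R,10S)-15-[(tert-butyldimethylsilyl)oxy]-18-hydroxy-ent-labda-8(17),13E-dien-3-yl (2Z)-2-methylbut-2-enoate | C=C1CC[C@H]2[C@@](C)(CC[C@@H](OC(=O)/C(C)=C\C)[C@]2(C)CO)[C@@H]1CC/C(C)=C/CO[Si](C)(C)C(C)(C)C
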